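**Plan**

1. Lignan numbering: oxolane O1–C7(aryl)–C8(C9H2OH)–C8'(C7'H2Ar')–C9'H2. The retrosynthesis first adds a temporary ether bond O9–C7', which gives the cis-fused 3,7-dioxabicyclo[3.3.0]octane of C2-symmetric syringaresinol. It then cuts aryl C1–C7 (bicyclic lactol + 2,6-dimethoxyphenol), O1–C7 (lactol closure), O9–C7' (benzylic etherification), C8'–C7' (aldol) and C8–C7 (conjugate vinylation).
2. Forward: butenolide → 4-vinyl lactone (a temporary ring that relays C8 to C8') → aldol with benzyl-protected syringaldehyde → triol → oxolane ring A (O9–C7') → vinyl cleaved and lactol ring B closed on C7 → arylation of C7 → hydrogenolysis reopens ring A and frees the phenol.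
3. Stereochemistry: C8 from the (S)-BINAP–rhodium conjugate vinylation; C8' from the trans aldol on the lactone (trans on the lactone becomes cis on the oxolane after the ring switch); C7' (removed at the end) from the trans-selective ring closure; C7 from attack on the convex face of the bicycle.
4. Enabling feature: C7 is the acetal-level carbon of the oxolane (bonded to O1), so it can become an oxocarbenium carbon. The aryl carbon to be joined is C4 of 2,6-dimethoxyphenol, para to OH with both ortho positions blocked by OMe. The C9 hydroxyl and C7' are cis on the oxolane, so the ether O9–C7' ties them into a bicycle whose convex face directs the arene and which keeps the second aryl ring (C2'/C6') away from C7.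

Key step: step 6

Remark: the benzyl ether of syringaldehyde is taken as commercially available.

**Route**

Step 1
Reactants: 1 furan-2(5H)-one; 2 potassium vinyltrifluoroborate
Product: 3 (S)-4-ethenyloxolan-2-one
Conditions: [Rh(cod)2]BF4 (3 mol%), (S)-BINAP (3.3 mol%), toluene/H2O (10:1), 100 °C
Reagents that add atoms: none
Why: Rhodium-catalysed asymmetric conjugate addition (Hayashi–Miyaura reaction) of the vinyl group to the butenolide should set C8 (lactone C4) as S, the (S)-ligand being the one expected from the model for cyclic enones and the assignment to be checked against the sign of rotation of this known lactone.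

Step 2
Reactants: 3 (S)-4-ethenyloxolan-2-one; 4 4-(benzyloxy)-3,5-dimethoxybenzaldehyde
Product: 6 (3S,4R)-3-{[4-(benzyloxy)-3,5-dimethoxyphenyl](hydroxy)methyl}-4-ethenyloxolan-2-one (3,4-trans; both carbinol epimers), via lithium enolate 5 (not isolated)
Conditions: LiN(iPr)2 (LDA, 1.1 equiv), THF, −78 °C; then 4, −78 °C; sat. aq. NH4Cl
Reagents that add atoms: none
Why: Aldol addition of the lithium lactone enolate to the aldehyde on the face anti to the C4 vinyl group should set C8' trans to C8 (the usual trans rule for 4-substituted butanolide enolates), while the carbinol carbon C7' forms as an epimer mixture that does not matter because it is ionised in step 4.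

Step 3
Reactants: 6 (3S,4R)-3-{[4-(benzyloxy)-3,5-dimethoxyphenyl](hydroxy)methyl}-4-ethenyloxolan-2-one
Product: 7 (2R,3R)-2-{[4-(benzyloxy)-3,5-dimethoxyphenyl](hydroxy)methyl}-3-ethenylbutane-1,4-diol (carbinol epimers)
Conditions: LiAlH4 (2.5 equiv), THF, 0 °C → rt; H2O, 15% aq. NaOH, H2O
Reagents that add atoms: none
Why: Hydride reduction of the lactone to the 1,4-diol leaves the stereocentres untouched and removes the temporary lactone ring, so that the trans relation set on the lactone becomes the cis relation of C9' and the vinyl group on the later oxolane.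

Step 4
Reactants: 7 (2R,3R)-2-{[4-(benzyloxy)-3,5-dimethoxyphenyl](hydroxy)methyl}-3-ethenylbutane-1,4-diol
Product: 9 [(2S,3R,4R)-2-[4-(benzyloxy)-3,5-dimethoxyphenyl]-4-ethenyloxolan-3-yl]methanol, via benzylic cation 8 (not isolated)
Conditions: BF3·OEt2 (0.3 equiv), CH2Cl2 (0.02 M), −20 → 0 °C; Et3N quench
Reagents that add atoms: none
Why: In this benzylic cycloetherification the acid ionises the electron-rich benzylic alcohol to a 4-alkoxybenzyl cation that the C9 hydroxyl captures 5-exo (the C9' hydroxyl could only give an oxetane), and the aryl group should settle trans to the neighbouring hydroxymethyl group on the less hindered face, a preference that reversible ionisation reinforces, which sets C7' as S.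

Step 5
Reactants: 9 [(2S,3R,4R)-2-[4-(benzyloxy)-3,5-dimethoxyphenyl]-4-ethenyloxolan-3-yl]methanol
Product: 12 (1R,5R,6S)-6-[4-(benzyloxy)-3,5-dimethoxyphenyl]-3,7-dioxabicyclo[3.3.0]octan-2-ol (cis-fused lactol; anomer mixture), via vicinal diol 10 (not isolated), via hydroxy aldehyde 11 (not isolated)
Conditions: OsO4 (2 mol%), NaIO4 (3 equiv), 2,6-lutidine (2 equiv), dioxane/H2O (3:1), rt
Reagents that add atoms: OsO4, O=[Os](=O)(=O)=O; NaIO4, [Na+].[O-]I(=O)(=O)=O (terminal source of the oxygen atom on C7)
Why: Lemieux–Johnson cleavage (catalytic dihydroxylation, then periodate glycol scission) turns the vinyl group into the C7 aldehyde, which lies cis to the C9' hydroxymethyl group and should close at once to the cis-fused lactol, the lutidine buffer guarding C8 against epimerisation and the anomeric carbon being left as a mixture.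

Step 6
Reactants: 12 (1R,5R,6S)-6-[4-(benzyloxy)-3,5-dimethoxyphenyl]-3,7-dioxabicyclo[3.3.0]octan-2-ol; 13 2,6-dimethoxyphenol
Product: 15 (1R,2S,5R,6S)-6-[4-(benzyloxy)-3,5-dimethoxyphenyl]-2-(4-hydroxy-3,5-dimethoxyphenyl)-3,7-dioxabicyclo[3.3.0]octane (the 4'-O-benzyl ether of (7S,8R,7'S,8'R)-syringaresinol), via oxocarbenium ion 14 (not isolated)
Conditions: 13 (3 equiv), BF3·OEt2 (0.5 equiv), 4 Å molecular sieves, CH2Cl2, −40 → −20 °C; Et3N quench
Reagents that add atoms: none
Why: BF3 ionises the lactol hydroxyl of 12 to the bicyclic oxocarbenium ion 14 (O9'=C7), which is attacked by C4 of 2,6-dimethoxyphenol, the carbon para to the hydroxyl whose two ortho positions carry methoxy groups, and rearomatisation gives the C-aryl product, attack through the phenol oxygen being reversible under the acid and draining into the C–C product. The closest known reaction type is the Friedel–Crafts C-arylation of lactols and cyclic acetals by phenols (aryl C-glycosylation), including the acid-promoted arylation of 6-aryl-3,7-dioxabicyclo[3.3.0]octan-2-ols to 2,6-diaryl furofurans. No ring is closed in this step. The new stereocentre C7 is controlled by the cis-fused bicycle: the arene approaches the convex (exo) face of ring B, anti to the C8–C9 bond, which places the aryl group trans to C9 (7S). The step needs attack by the external phenol instead of by the resident aryl ring, para instead of meta substitution, and the kinetic exo product; the temporary O9–C7' ring holds the resident aryl group exo on ring A where its C2'/C6' cannot reach C7, the free para-hydroxyl directs the substitution, and low temperature with sub-stoichiometric acid should keep the benzylic ethers from ionising.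

Step 7
Reactants: 15 (1R,2S,5R,6S)-6-[4-(benzyloxy)-3,5-dimethoxyphenyl]-2-(4-hydroxy-3,5-dimethoxyphenyl)-3,7-dioxabicyclo[3.3.0]octane
Product: 17 (+)-(7S,8R,8'R)-5,5'-dimethoxylariciresinol, via syringaresinol 16 (not isolated)
Conditions: H2 (1 atm), 10% Pd/C, EtOAc/MeOH (1:1), rt; hydrogen uptake monitored and the reaction stopped when 16 is consumed
Reagents that add atoms: none
Why: Palladium-catalysed hydrogenolysis should first remove the aryl benzyl ether to give C2-symmetric 16 and then cleave the temporary benzylic ether bond O9–C7' to the benzylic CH2 and the free C9 hydroxyl (mono-hydrogenolysis of a furofuran to a 7,9'-epoxylignan), the two benzylic C–O bonds of 16 being homotopic so that no site selectivity is needed and C7, C8 and C8' are not touched.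

**Compound list**

1 | furan-2(5H)-one | O=C1C=CCO1 | starting material
2 | potassium vinyltrifluoroborate | [K+].C=C[B-](F)(F)F | starting material
3 | (S)-4-ethenyloxolan-2-one | C=C[C@H]1COC(=O)C1 | intermediate
4 | 4-(benzyloxy)-3,5-dimethoxybenzaldehyde | COc1cc(C=O)cc(OC)c1OCc1ccccc1 | starting material
5 | lithium enolate of 3 (lithium (R)-4-ethenyl-4,5-dihydrofuran-2-olate) | C=C[C@H]1COC([O-])=C1.[Li+] | intermediate
6 | (3S,4R)-3-{[4-(benzyloxy)-3,5-dimethoxyphenyl](hydroxy)methyl}-4-ethenyloxolan-2-one (3,4-trans; carbinol epimers) | C=C[C@H]1COC(=O)[C@@H]1C(O)c1cc(OC)c(OCc2ccccc2)c(OC)c1 | intermediate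
7 | (2R,3R)-2-{[4-(benzyloxy)-3,5-dimethoxyphenyl](hydroxy)methyl}-3-ethenylbutane-1,4-diol (carbinol epimers) | C=C[C@@H](CO)[C@H](CO)C(O)c1cc(OC)c(OCc2ccccc2)c(OC)c1 | intermediate
8 | benzylic cation from 7 (C7' cation; other centres as in 7) | C=C[C@@H](CO)[C@H](CO)[CH+]c1cc(OC)c(OCc2ccccc2)c(OC)c1 | intermediate
9 | [(2S,3R,4R)-2-[4-(benzyloxy)-3,5-dimethoxyphenyl]-4-ethenyloxolan-3-yl]methanol (aryl trans to CH2OH; CH2OH cis to vinyl) | C=C[C@H]1CO[C@H](c2cc(OC)c(OCc3ccccc3)c(OC)c2)[C@H]1CO | intermediate
10 | vicinal diol from 9 (vinyl replaced by CH(OH)CH2OH; ring configuration as in 9; diol epimers) | OCC(O)[C@H]1CO[C@H](c2cc(OC)c(OCc3ccccc3)c(OC)c2)[C@H]1CO | intermediate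
11 | hydroxy aldehyde from 9 (vinyl replaced by CHO; ring configuration as in 9; CHO cis to CH2OH) | O=C[C@H]1CO[C@H](c2cc(OC)c(OCc3ccccc3)c(OC)c2)[C@H]1CO | intermediate
12 | (1R,5R,6S)-6-[4-(benzyloxy)-3,5-dimethoxyphenyl]-3,7-dioxabicyclo[3.3.0]octan-2-ol (cis-fused; aryl exo; anomer mixture) | COc1cc([C@H]2OC[C@H]3[C@@H]2COC3O)cc(OC)c1OCc1ccccc1 | intermediate
13 | 2,6-dimethoxyphenol | COc1cccc(OC)c1O | starting material
14 | bicyclic oxocarbenium ion from 12 (O9'=C7 cation) | COc1cc([C@H]2OC[C@H]3[C@@H]2C[O+]=C3)cc(OC)c1OCc1ccccc1 | intermediate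
15 | (1R,2S,5R,6S)-6-[4-(benzyloxy)-3,5-dimethoxyphenyl]-2-(4-hydroxy-3,5-dimethoxyphenyl)-3,7-dioxabicyclo[3.3.0]octane (both aryl groups exo) | COc1cc([C@H]2OC[C@H]3[C@@H]2CO[C@@H]3c2cc(OC)c(O)c(OC)c2)cc(OC)c1OCc1ccccc1 | intermediate
16 | (7S,8R,7'S,8'R)-syringaresinol | COc1cc([C@H]2OC[C@H]3[C@@H]2CO[C@@H]3c2cc(OC)c(O)c(OC)c2)cc(OC)c1O | intermediate
17 | (+)-(7S,8R,8'R)-5,5'-dimethoxylariciresinol, [(2S,3R,4R)-2-(4-hydroxy-3,5-dimethoxyphenyl)-4-(4-hydroxy-3,5-dimethoxybenzyl)oxolan-3-yl]methanol | COc1cc(C[C@H]2CO[C@H](c3cc(OC)c(O)c(OC)c3)[C@H]2CO)cc(OC)c1O | target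

**Step count and risks**

Total step count: 7. Longest linear sequence: 7 steps (from 1).

Steps most likely to fail:

Step 6. The arylation may lose configuration at C7 or C7' through reversible ionisation of the benzylic ethers, may occur at the carbon meta to the phenol hydroxyl, or may go on to a second arylation after ring opening. The fallback sets out from 12 and replaces the cationic arylation by a carbonyl addition. Commercial 4-bromo-2,6-dimethoxyphenol is benzylated (BnBr, K2CO3, DMF) to 2-(benzyloxy)-5-bromo-1,3-dimethoxybenzene F1, which with Mg in THF gives [4-(benzyloxy)-3,5-dimethoxyphenyl]magnesium bromide F2. Two equivalents of F2 should open lactol 12 and add to its aldehyde form to give the diol F3. Brief acid treatment (camphorsulfonic acid cat., CH2Cl2, 0 °C) should close ring B through the benzylic cation on the convex face to the bis(benzyl ether) of syringaresinol F4. Under the conditions of step 7, F4 rejoins the route at 16.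

Step 7. The hydrogenolysis may run on to scission of the second benzylic C–O bond, since the product still carries one. The fallback sets out from 15 and replaces the scission of a symmetric intermediate by a site-selective ionic hydrogenation of an electronically differentiated one. Acetylation of the free phenol (Ac2O, pyridine) gives the acetate F5. Transfer hydrogenolysis (1,4-cyclohexadiene, Pd/C, EtOH) should remove only the benzyl ether to give the phenol F6, in which only the aryl group on C7' has a free para-hydroxyl. Et3SiH with BF3·OEt2 in CH2Cl2 at −78 °C should then open only the O9–C7' bond, through the para-quinone-methide-type cation, to the ring-opened acetate F7. Methanolysis (K2CO3, MeOH) returns to the route at 17.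

Step 1. The conjugate vinylation may suffer from slow transmetallation, protodeboronation or poor discrimination of the enantiofaces of the small butenolide. The fallback sets out from 1 and replaces asymmetric catalysis by a resolution. Copper-catalysed conjugate addition of vinylmagnesium bromide (CuBr·SMe2 cat., Me3SiCl, THF, −78 °C) gives racemic 4-ethenyloxolan-2-one F8. Aminolysis with (S)-1-phenylethylamine and AlMe3 gives two diastereomeric hydroxy amides, from which (3S)-3-(hydroxymethyl)-N-[(1S)-1-phenylethyl]pent-4-enamide F9 is separated by chromatography or crystallisation. Acid-catalysed relactonisation (TsOH, toluene, heat) returns to the route at 3.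

Further compounds
F1 | step 6 | 2-(benzyloxy)-5-bromo-1,3-dimethoxybenzene | COc1cc(Br)cc(OC)c1OCc1ccccc1
F2 | step 6 | [4-(benzyloxy)-3,5-dimethoxyphenyl]magnesium bromide | COc1cc([Mg]Br)cc(OC)c1OCc1ccccc1
F3 | step 6 | [(2S,3R,4R)-2-[4-(benzyloxy)-3,5-dimethoxyphenyl]-4-{[4-(benzyloxy)-3,5-dimethoxyphenyl](hydroxy)methyl}oxolan-3-yl]methanol (carbinol epimers) | OC(c1cc(OC)c(OCc2ccccc2)c(OC)c1)[C@H]1CO[C@H](c2cc(OC)c(OCc3ccccc3)c(OC)c2)[C@H]1CO
F4 | step 6 | (1R,2S,5R,6S)-2,6-bis[4-(benzyloxy)-3,5-dimethoxyphenyl]-3,7-dioxabicyclo[3.3.0]octane | COc1cc([C@H]2OC[C@H]3[C@@H]2CO[C@@H]3c2cc(OC)c(OCc3ccccc3)c(OC)c2)cc(OC)c1OCc1ccccc1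
F5 | step 7 | 4-O-acetyl-4'-O-benzyl-(7S,8R,7'S,8'R)-syringaresinol | COc1cc([C@H]2OC[C@H]3[C@@H]2CO[C@@H]3c2cc(OC)c(OC(C)=O)c(OC)c2)cc(OC)c1OCc1ccccc1
F6 | step 7 | 4-O-acetyl-(7S,8R,7'S,8'R)-syringaresinol | COc1cc([C@H]2OC[C@H]3[C@@H]2CO[C@@H]3c2cc(OC)c(OC(C)=O)c(OC)c2)cc(OC)c1O
F7 | step 7 | 4-O-acetyl-(7S,8R,8'R)-5,5'-dimethoxylariciresinol (acetate on the aryl group at C7) | COc1cc(C[C@H]2CO[C@H](c3cc(OC)c(OC(C)=O)c(OC)c3)[C@H]2CO)cc(OC)c1O
F8 | step 1 | racemic 4-ethenyloxolan-2-one | C=CC1COC(=O)C1
F9 | step 1 | (3S)-3-(hydroxymethyl)-N-[(1S)-1-phenylethyl]pent-4-enamide | C=C[C@@H](CO)CC(=O)N[C@@H](C)c1ccccc1
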